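Rings A and C are cut out of a 4-hydroxy-2-pyrone. Ring A is a phloroglucinol with oxygen on C5, C7 and C8a and the acyl carbon C4 on C4a, the pattern of a triketide folded by Claisen condensation, and C2 is an enol-ether carbon within reach of O1. In one operation methoxide opens pyrone 15 to a triketo ester, C4a closes onto the ester carbon (C4a–C5, ring A) and a ring-A phenoxide displaces methoxide at C2 (O1–C2, ring C), giving isoflavone 18. Precursor 15 is triacetic acid lactone acylated on its methyl group by the ring-B α-aryl-β-methoxyacryloyl unit. Transfer hydrogenation then sets C3.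

Key step: step 9

Remark on configuration: the stereo-SMILES is read as (3S) (CIP order at C3: C4 > C2 > C1′ > H). The (S,S)-catalyst in step 11 is chosen from the usual sense of this catalyst family ((S,S) gives (S)-benzylic alcohols), which corresponds to the cis-(3S,4S)-isoflavan-4-ol; this assignment is to be confirmed on the first batch.

Remark on ring B: the target needs the pyran oxygen ortho and the free phenol para to C1′. Direct chromenylation of 2,4-dihydroxybenzaldehyde would etherify O4 and give the 6-formyl-5-hydroxychromene, the wrong isomer. O4 is therefore capped first and the chelated O2 is propargylated, so the Claisen shift can only go to C3 and gives the 8-formyl chromene.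

Remark on the precursor: the acyl donor 13 has no α-hydrogen, so it cannot quench the pyrone dianion. The enol ether is a methyl ether to match methoxide/methanol, and the ring-B phenol is a base-stable MOM ether. The enol-ether geometry (drawn E) is erased when ring C closes.

Step 1
Reactants: 1 2,4-dihydroxybenzaldehyde
Product: 2 2-hydroxy-4-(methoxymethoxy)benzaldehyde
Conditions: MOMCl (1.05 equiv), K2CO3, acetone, 0 to 20 °C
Reagents that add atoms: chloromethyl methyl ether (MOMCl), COCCl
Why: Williamson-type O-alkylation, in which the O2–H is hydrogen-bonded to the aldehyde and less acidic, so one equivalent of MOMCl should etherify O4 only.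

Step 2
Reactants: 2 2-hydroxy-4-(methoxymethoxy)benzaldehyde; 3 3-chloro-3-methylbut-1-yne
Product: 4 4-(methoxymethoxy)-2-[(2-methylbut-3-yn-2-yl)oxy]benzaldehyde
Conditions: DBU, CuCl2·2H2O (cat.), MeCN, 0 to 20 °C
Reagents that add atoms: none
Why: Copper-catalysed propargylic etherification (substitution through a copper acetylide/allenylidene), in which DBU ionises the chelated O2–H, the only phenol left, so the tertiary propargyl ether should form at O2.

Step 3
Reactants: 4 4-(methoxymethoxy)-2-[(2-methylbut-3-yn-2-yl)oxy]benzaldehyde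
Product: 6 5-(methoxymethoxy)-2,2-dimethyl-2H-chromene-8-carbaldehyde, via ortho-allenylphenol 5 (not isolated)
Conditions: o-xylene, 145 °C
Reagents that add atoms: none
Why: Thermal aromatic propargyl Claisen rearrangement followed by 1,5-hydrogen shift and oxa-6π electrocyclisation, in which C1 is blocked by the formyl group so the [3,3] shift can only reach C3 and the pyran ring must fuse between the two oxygens with its oxygen ortho to the aldehyde.

Step 4
Reactants: 6 5-(methoxymethoxy)-2,2-dimethyl-2H-chromene-8-carbaldehyde; 7 p-toluenesulfonylmethyl isocyanide (TosMIC)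
Product: 8 2-[5-(methoxymethoxy)-2,2-dimethyl-2H-chromen-8-yl]acetonitrile
Conditions: t-BuOK, DME, −40 °C; then MeOH, 65 °C
Reagents that add atoms: none
Why: Van Leusen reductive cyanation, in which the TosMIC anion adds to the aldehyde and base-induced fragmentation in methanol expels sulfinate and formate to leave the one-carbon-homologated nitrile under wholly basic conditions that spare the MOM ether and the chromene.

Step 5
Reactants: 8 2-[5-(methoxymethoxy)-2,2-dimethyl-2H-chromen-8-yl]acetonitrile
Product: 9 2-[5-(methoxymethoxy)-2,2-dimethyl-2H-chromen-8-yl]acetic acid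
Conditions: KOH, EtOH/H2O, 85 °C; then 1 M HCl to pH 4, 0 °C
Reagents that add atoms: water, O; potassium hydroxide, [K+].[OH-]
Why: Alkaline nitrile hydrolysis, to which the aryl MOM ether and the 2,2-dimethylchromene are inert, with the acid set free by cold dilute acid only to pH 4.

Step 6
Reactants: 9 2-[5-(methoxymethoxy)-2,2-dimethyl-2H-chromen-8-yl]acetic acid
Product: 10 N-methoxy-N-methyl-2-[5-(methoxymethoxy)-2,2-dimethyl-2H-chromen-8-yl]acetamide
Conditions: 1,1′-carbonyldiimidazole, CH2Cl2, 20 °C; then MeNH(OMe)·HCl, 20 °C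
Reagents that add atoms: N,O-dimethylhydroxylamine hydrochloride, CNOC.Cl
Why: Amide coupling through the acyl imidazolide, which runs under near-neutral conditions and should give the Weinreb amide without touching the acid-sensitive groups.

Step 7
Reactants: 10 N-methoxy-N-methyl-2-[5-(methoxymethoxy)-2,2-dimethyl-2H-chromen-8-yl]acetamide; 11 methyl formate
Product: 13 (E)-N,3-dimethoxy-N-methyl-2-[5-(methoxymethoxy)-2,2-dimethyl-2H-chromen-8-yl]prop-2-enamide, via sodium formyl enolate 12 (not isolated)
Conditions: NaH, HCO2Me, DMF, 0 to 20 °C; then Me2SO4, 20 °C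
Reagents that add atoms: dimethyl sulfate, COS(=O)(=O)OC
Why: Crossed Claisen formylation of the benzylic amide enolate followed by O-methylation of the formyl enolate by a hard electrophile in DMF (the standard β-methoxyacrylate construction), expected to give mainly the E isomer, whose geometry is of no consequence later.

Step 8
Reactants: 13 (E)-N,3-dimethoxy-N-methyl-2-[5-(methoxymethoxy)-2,2-dimethyl-2H-chromen-8-yl]prop-2-enamide; 14 4-hydroxy-6-methyl-2H-pyran-2-one
Product: 15 4-hydroxy-6-{(E)-4-methoxy-3-[5-(methoxymethoxy)-2,2-dimethyl-2H-chromen-8-yl]-2-oxobut-3-en-1-yl}-2H-pyran-2-one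
Conditions: 14 (2 equiv), LiN(iPr)2 (4 equiv), THF, −78 to −20 °C; then 13, −78 to 0 °C; AcOH, −20 °C
Reagents that add atoms: none
Why: Weinreb ketone synthesis with the O,C-dianion of triacetic acid lactone, a nucleophile known to be acylated at its methyl carbon, in which lithium chelation by the N-methoxy amide should direct 1,2-addition, the tetrahedral chelate stops over-addition, and no free amide base is left to attack 13.

Step 9
Reactants: 15 4-hydroxy-6-{(E)-4-methoxy-3-[5-(methoxymethoxy)-2,2-dimethyl-2H-chromen-8-yl]-2-oxobut-3-en-1-yl}-2H-pyran-2-one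
Product: 18 5,7-dihydroxy-3-[5-(methoxymethoxy)-2,2-dimethyl-2H-chromen-8-yl]-4H-chromen-4-one, via triketo ester 16 (not isolated), via acylphloroglucinol 17 (not isolated)
Conditions: Mg(OMe)2, dry MeOH, 65 °C; then AcOH, 0 °C
Reagents that add atoms: none
Why: Mg(OMe)2 adds methoxide to the lactone carbonyl and opens the pyrone to the magnesium chelate of triketo ester 16, whose C6 methylene (future C4a) attacks the ester carbonyl in a 6-exo-trig Claisen (Dieckmann-type) condensation and aromatises to acylphloroglucinol 17 (ring A). An ortho phenoxide of 17 then adds to C2 of the β-methoxy enone and expels methoxide (6-endo-trig oxa-Michael addition–elimination), which closes ring C as the chromone. The closest known reaction types are the Mg(OMe)2-mediated conversion of 6-(2-oxoalkyl)-4-hydroxy-2-pyrones into acylphloroglucinols and the cyclisation of 2-hydroxyaryl β-alkoxyvinyl ketones to chromones, here run in one flask. No stereocentre is formed. The selectivity needed is Claisen over aldol folding (C2 methylene onto the C7 ketone, which would give a resorcylate); the substrate secures it because that ketone is a vinylogous ester carbonyl, deactivated and shielded by the twisted ring B, while magnesium chelation of the 3,5-diketo ester holds the Claisen-competent fold. Methoxide in dry methanol matches both the methyl ester and the methyl enol ether, so exchange is degenerate and the C2 carbon is not lost by hydrolysis; if the C5 enolate oxygen closes on C2 first, the resulting 4-pyranone can still fold to the same isoflavone.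

Step 10
Reactants: 18 5,7-dihydroxy-3-[5-(methoxymethoxy)-2,2-dimethyl-2H-chromen-8-yl]-4H-chromen-4-one
Product: 19 5,7-bis(methoxymethoxy)-3-[5-(methoxymethoxy)-2,2-dimethyl-2H-chromen-8-yl]-4H-chromen-4-one
Conditions: NaH, MOMCl, DMF, 0 to 20 °C
Reagents that add atoms: chloromethyl methyl ether (MOMCl), COCCl
Why: Williamson etherification of both phenoxides, with the strong base needed to ionise the hydrogen-bonded O5–H, which should give a fully MOM-protected substrate for the reduction.

Step 11
Reactants: 19 5,7-bis(methoxymethoxy)-3-[5-(methoxymethoxy)-2,2-dimethyl-2H-chromen-8-yl]-4H-chromen-4-one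
Product: 21 (3S,4S)-5,7-bis(methoxymethoxy)-3-[5-(methoxymethoxy)-2,2-dimethyl-2H-chromen-8-yl]chroman-4-ol, via racemic isoflavanone 20 (not isolated)
Conditions: RuCl(p-cymene)[(S,S)-TsDPEN] (5 mol %), HCO2H/Et3N (5:2), EtOAc, 40 °C
Reagents that add atoms: none
Why: Noyori–Ikariya asymmetric transfer hydrogenation under dynamic kinetic resolution, in which conjugate hydride transfer gives isoflavanone 20, C3 epimerises quickly in the amine buffer, and the (S,S)-catalyst reduces the (3S)-ketone faster with hydride entering C4 anti to the aryl group, so both C3 and C4 of the cis-alcohol should be set by the catalyst.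

Step 12
Reactants: 21 (3S,4S)-5,7-bis(methoxymethoxy)-3-[5-(methoxymethoxy)-2,2-dimethyl-2H-chromen-8-yl]chroman-4-ol
Product: 22 (3S)-5,7-bis(methoxymethoxy)-3-[5-(methoxymethoxy)-2,2-dimethyl-2H-chromen-8-yl]chroman-4-one
Conditions: Dess–Martin periodinane, CH2Cl2, 0 to 20 °C
Reagents that add atoms: none
Why: Dess–Martin oxidation of the benzylic alcohol under non-basic conditions should return the C4 ketone without enolising C3, so the (3S) centre from step 11 is kept.

Step 13
Reactants: 22 (3S)-5,7-bis(methoxymethoxy)-3-[5-(methoxymethoxy)-2,2-dimethyl-2H-chromen-8-yl]chroman-4-one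
Product: 23 (3S)-5,7-dihydroxy-3-(5-hydroxy-2,2-dimethyl-2H-chromen-8-yl)chroman-4-one
Conditions: 3 M aq. HCl, MeOH/THF, 40 °C, stopped at full conversion
Reagents that add atoms: none
Why: Acid-catalysed acetal exchange (MOM cleavage) in methanol, in which the three MOM groups leave as dimethoxymethane under mild acid that 2,2-dimethylchromenes tolerate and under which acid-catalysed enolisation at C3 should be slow.

Compound list
1 | 2,4-dihydroxybenzaldehyde | O=Cc1ccc(O)cc1O | starting material
2 | 2-hydroxy-4-(methoxymethoxy)benzaldehyde | COCOc1ccc(C=O)c(O)c1 | intermediate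
3 | 3-chloro-3-methylbut-1-yne | CC(C)(Cl)C#C | starting material
4 | 4-(methoxymethoxy)-2-[(2-methylbut-3-yn-2-yl)oxy]benzaldehyde | COCOc1ccc(C=O)c(OC(C)(C)C#C)c1 | intermediate
5 | 2-hydroxy-4-(methoxymethoxy)-3-(3-methylbuta-1,2-dien-1-yl)benzaldehyde (ortho-allenylphenol, formed in the flask) | COCOc1ccc(C=O)c(O)c1C=C=C(C)C | intermediate
6 | 5-(methoxymethoxy)-2,2-dimethyl-2H-chromene-8-carbaldehyde | COCOc1ccc(C=O)c2OC(C)(C)C=Cc12 | intermediate
7 | p-toluenesulfonylmethyl isocyanide (TosMIC) | Cc1ccc(cc1)S(=O)(=O)C[N+]#[C-] | starting material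
8 | 2-[5-(methoxymethoxy)-2,2-dimethyl-2H-chromen-8-yl]acetonitrile | COCOc1ccc(CC#N)c2OC(C)(C)C=Cc12 | intermediate
9 | 2-[5-(methoxymethoxy)-2,2-dimethyl-2H-chromen-8-yl]acetic acid | COCOc1ccc(CC(=O)O)c2OC(C)(C)C=Cc12 | intermediate
10 | N-methoxy-N-methyl-2-[5-(methoxymethoxy)-2,2-dimethyl-2H-chromen-8-yl]acetamide | COCOc1ccc(CC(=O)N(C)OC)c2OC(C)(C)C=Cc12 | intermediate
11 | methyl formate | COC=O | starting material
12 | sodium (E)-3-[methoxy(methyl)amino]-2-[5-(methoxymethoxy)-2,2-dimethyl-2H-chromen-8-yl]-3-oxoprop-1-en-1-olate (formyl enolate, formed in the flask) | [Na+].[O-]/C=C(/C(=O)N(C)OC)c1ccc(OCOC)c2C=CC(C)(C)Oc12 | intermediate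
13 | (E)-N,3-dimethoxy-N-methyl-2-[5-(methoxymethoxy)-2,2-dimethyl-2H-chromen-8-yl]prop-2-enamide | CO/C=C(/C(=O)N(C)OC)c1ccc(OCOC)c2C=CC(C)(C)Oc12 | intermediate
14 | 4-hydroxy-6-methyl-2H-pyran-2-one | CC1=CC(O)=CC(=O)O1 | starting material
15 | 4-hydroxy-6-{(E)-4-methoxy-3-[5-(methoxymethoxy)-2,2-dimethyl-2H-chromen-8-yl]-2-oxobut-3-en-1-yl}-2H-pyran-2-one | CO/C=C(/C(=O)CC1=CC(O)=CC(=O)O1)c1ccc(OCOC)c2C=CC(C)(C)Oc12 | intermediate
16 | methyl (E)-9-methoxy-8-[5-(methoxymethoxy)-2,2-dimethyl-2H-chromen-8-yl]-3,5,7-trioxonon-8-enoate (formed in the flask) | CO/C=C(/C(=O)CC(=O)CC(=O)CC(=O)OC)c1ccc(OCOC)c2C=CC(C)(C)Oc12 | intermediate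
17 | (E)-3-methoxy-2-[5-(methoxymethoxy)-2,2-dimethyl-2H-chromen-8-yl]-1-(2,4,6-trihydroxyphenyl)prop-2-en-1-one (formed in the flask) | CO/C=C(/C(=O)c1c(O)cc(O)cc1O)c1ccc(OCOC)c2C=CC(C)(C)Oc12 | intermediate
18 | 5,7-dihydroxy-3-[5-(methoxymethoxy)-2,2-dimethyl-2H-chromen-8-yl]-4H-chromen-4-one | CC1(C)C=Cc2c(OCOC)ccc(C3=COc4cc(O)cc(O)c4C3=O)c2O1 | intermediate
19 | 5,7-bis(methoxymethoxy)-3-[5-(methoxymethoxy)-2,2-dimethyl-2H-chromen-8-yl]-4H-chromen-4-one | CC1(C)C=Cc2c(OCOC)ccc(C3=COc4cc(OCOC)cc(OCOC)c4C3=O)c2O1 | intermediate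
20 | rac-5,7-bis(methoxymethoxy)-3-[5-(methoxymethoxy)-2,2-dimethyl-2H-chromen-8-yl]chroman-4-one (formed in the flask, C3 epimerising) | CC1(C)C=Cc2c(OCOC)ccc(C3COc4cc(OCOC)cc(OCOC)c4C3=O)c2O1 | intermediate
21 | (3S,4S)-5,7-bis(methoxymethoxy)-3-[5-(methoxymethoxy)-2,2-dimethyl-2H-chromen-8-yl]chroman-4-ol (3,4-cis) | CC1(C)C=Cc2c(OCOC)ccc([C@H]3COc4cc(OCOC)cc(OCOC)c4[C@H]3O)c2O1 | intermediate
22 | (3S)-5,7-bis(methoxymethoxy)-3-[5-(methoxymethoxy)-2,2-dimethyl-2H-chromen-8-yl]chroman-4-one | CC1(C)C=Cc2c(OCOC)ccc([C@H]3COc4cc(OCOC)cc(OCOC)c4C3=O)c2O1 | intermediate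
23 | (3S)-5,7-dihydroxy-3-(5-hydroxy-2,2-dimethyl-2H-chromen-8-yl)chroman-4-one | CC1(C)C=Cc2c(O)ccc([C@H]3COc4cc(O)cc(O)c4C3=O)c2O1 | target

Total step count: 13. Longest linear sequence: 13 steps (1 to 23); compounds 3, 7, 11 and 14 are commercial and enter directly.

Steps most likely to fail

Step 9. The triketo ester may fold the aldol way (C2 onto the C7 ketone) to a resorcylate, the pyronate may open too slowly, or adventitious water may hydrolyse the enol ether with loss of the C2 carbon. The fallback builds ring A from a preformed phloroglucinol by known reactions; it sets out from 13 and comes back at 19. Phloroglucinol is converted with MOMCl and iPr2NEt into 1,3,5-tris(methoxymethoxy)benzene F1, which is ortho-lithiated with n-BuLi in THF at 0 °C and added to Weinreb amide 13 at −78 °C to give the aryl β-methoxyvinyl ketone F2. Treatment with HCl in MeOH at 45 °C removes the MOM groups, and the freed ortho phenol closes ring C by addition–elimination to give the triol isoflavone F3. NaH and MOMCl in DMF then protect all three phenols and give 19.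

Step 8. The dianion may attack the β-methoxy carbon (addition–elimination) instead of the amide carbonyl, or may add too slowly to the deactivated vinylogous carbamate carbonyl. The fallback replaces acylation by aldol addition and oxidation; it sets out from 13 and comes back at 15. Reduction of 13 with iBu2AlH in THF at −78 °C gives the (E)-3-methoxy-2-arylacrolein F4, whose aldehyde carbonyl is far more electrophilic than its β-carbon. Addition of the same pyrone dianion (THF, −78 °C) gives the racemic allylic carbinol F5, and MnO2 in CH2Cl2 oxidises this allylic alcohol to ketone 15.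

Step 13. Acid may enolise C3 and erode the enantiomeric purity, or protonate the chromene alkene and add methanol, while three MOM groups are being removed. The fallback moves the acid step before the stereocentre and ends with a buffered fluoride desilylation; it sets out from 18 and comes back at 23. HCl in MeOH at 45 °C converts 18 into the triol isoflavone F3, and TBSOTf with 2,6-lutidine in CH2Cl2 gives the tris-TBS isoflavone F6. Transfer hydrogenation as in step 11 should give the (3S,4S)-tris-TBS isoflavan-4-ol F7, and Dess–Martin periodinane gives the (3S)-tris-TBS isoflavanone F8. HF·pyridine buffered with pyridine in THF at 0 °C then releases 23 without exposure to acid or base strong enough to enolise C3.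

Further compounds
F1 | step 9 | 1,3,5-tris(methoxymethoxy)benzene | COCOc1cc(OCOC)cc(OCOC)c1
F2 | step 9 | (E)-3-methoxy-2-[5-(methoxymethoxy)-2,2-dimethyl-2H-chromen-8-yl]-1-[2,4,6-tris(methoxymethoxy)phenyl]prop-2-en-1-one | CO/C=C(/C(=O)c1c(OCOC)cc(OCOC)cc1OCOC)c1ccc(OCOC)c2C=CC(C)(C)Oc12
F3 | step 9 | 5,7-dihydroxy-3-(5-hydroxy-2,2-dimethyl-2H-chromen-8-yl)-4H-chromen-4-one | CC1(C)C=Cc2c(O)ccc(C3=COc4cc(O)cc(O)c4C3=O)c2O1
F4 | step 8 | (E)-3-methoxy-2-[5-(methoxymethoxy)-2,2-dimethyl-2H-chromen-8-yl]prop-2-enal | CO/C=C(/C=O)c1ccc(OCOC)c2C=CC(C)(C)Oc12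
F5 | step 8 | rac-4-hydroxy-6-{(E)-2-hydroxy-4-methoxy-3-[5-(methoxymethoxy)-2,2-dimethyl-2H-chromen-8-yl]but-3-en-1-yl}-2H-pyran-2-one | CO/C=C(/C(O)CC1=CC(O)=CC(=O)O1)c1ccc(OCOC)c2C=CC(C)(C)Oc12
F6 | step 13 | 5,7-bis(tert-butyldimethylsilyloxy)-3-[5-(tert-butyldimethylsilyloxy)-2,2-dimethyl-2H-chromen-8-yl]-4H-chromen-4-one | CC1(C)C=Cc2c(O[Si](C)(C)C(C)(C)C)ccc(C3=COc4cc(O[Si](C)(C)C(C)(C)C)cc(O[Si](C)(C)C(C)(C)C)c4C3=O)c2O1
F7 | step 13 | (3S,4S)-5,7-bis(tert-butyldimethylsilyloxy)-3-[5-(tert-butyldimethylsilyloxy)-2,2-dimethyl-2H-chromen-8-yl]chroman-4-ol | CC1(C)C=Cc2c(O[Si](C)(C)C(C)(C)C)ccc([C@H]3COc4cc(O[Si](C)(C)C(C)(C)C)cc(O[Si](C)(C)C(C)(C)C)c4[C@H]3O)c2O1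
F8 | step 13 | (3S)-5,7-bis(tert-butyldimethylsilyloxy)-3-[5-(tert-butyldimethylsilyloxy)-2,2-dimethyl-2H-chromen-8-yl]chroman-4-one | CC1(C)C=Cc2c(O[Si](C)(C)C(C)(C)C)ccc([C@H]3COc4cc(O[Si](C)(C)C(C)(C)C)cc(O[Si](C)(C)C(C)(C)C)c4C3=O)c2O1
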